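## Analysis of the target

Compound 32 (C42H30O23) is a chain of seven benzene rings, A to G, joined only by six diaryl ether oxygens: A4–O–B1, B4–O–C1, C4–O–D1, D6–O–E1, E4–O–F1 and F4–O–G1. It carries seventeen free phenolic hydroxyls and has no stereocentre and no stereogenic axis, so the whole problem is one of constitution.

Rings A, B, C, E and F share one pattern: oxygen at positions 1, 3, 4 and 5, with CH at 2 and 6. Ring D is penta-oxygenated, with vicinal ether oxygens at D1 and D6 and a single CH at D2. Ring G is a 3,4,5-trihydroxyphenyl group bound through G1.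

Every ether oxygen therefore sits between a carbon flanked by two oxygenated carbons (A4, B4, C4, D6, E4, F4) and a carbon flanked by two CH groups (B1, C1, D1, E1, F1, G1). This gives each ether a natural polarity for its formation.

The free polyphenol is the sensitive feature. The pyrogallol units G3–G5 and D3–D5 and the para-dioxygenated rings oxidise readily to quinones in air or base. All hydroxyls are therefore carried as alkyl ethers and released in the last step under acidic, oxygen-free conditions.

The difficulties are six hindered, electron-rich diaryl ethers, intermediates that differ only by one repeating unit, and sixteen ether cleavages in one operation.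

The strategy rests on ring G. Its ether carbon G1 is para to the hydroxyl carbon G4, with CH at G2 and G6 and oxygen at G3 and G5. This 4-aryloxyphenol is the pattern a chromium carbene benzannulation produces when the carbene carbon (G1) already carries the aryloxy group and a carbonyl ligand becomes G4.

## Retrosynthetic reasoning

**32 to 31.** The sixteen O–alkyl bonds (fourteen O–methyl, two O–ethyl on ring G) are cut first. Small alkyl ethers are the only masks that survive phenoxide SNAr, peracid, organolithium and chromium carbonyl chemistry alike. The six aryl–O–aryl bonds cannot be attacked at carbon by halide, so one Lewis-acid dealkylation of 31 should release all seventeen hydroxyls together.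

**31 to 28 and 29.** Ring G is taken apart at G1–G6, G4–G5 and G3–G4. G1 is the carbene carbon of 28 and already holds the hexamer on oxygen. G2 and G3 are the ethoxyvinyl carbons, G4 is one carbonyl ligand of the metal, and G5 and G6 are the two carbons of 29.

The same 1,4-dioxygenated pattern occurs in rings A, B, C, E and F. Only at the chain terminus, however, does the annulation need a single large component, with every other piece small and usable in excess. What is gained is that the F4–O–G1 ether is made at a carbene carbon at low temperature instead of by a seventh aryl–oxygen coupling. The G4 hydroxyl also appears free and distinct from its neighbours, and G4 could be labelled from the carbonyl ligand.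

The forward step has to insert 29 with its CH carbon on the carbene carbon and pass through dienylcarbene 30. It must then force a carbonyl ligand onto the ethoxy-stabilised carbene centre and close the ring.

**28 to 21 and 26.** The bond between the F4 oxygen and the carbene carbon is cut, with acyloxycarbene 27 as the activated form of 26. A tempting alternative, conjugate addition of an alcohol to an aryloxy(alkynyl)carbene, is not used. An aryloxide is a far better leaving group at a carbene carbon than an alkoxide, so exchange at the carbene carbon would compete with the conjugate addition. The complete 2-ethoxyvinyl unit is therefore already present in 26, and phenol 21 has only to displace acetate.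

**26 to 22 and 23.** The acyl carbon–vinyl carbon bond is cut. Bromine–lithium exchange on 22 gives 24, the 2-alkoxyvinyl nucleophile that is dependably generated, and 24 adds to a carbonyl ligand of 23 to give 25. This fixes the ring-G ethers as ethyl and the vinyl geometry as Z. Neither matters for the outcome, because the vinyl geometry is lost on aromatisation and the ethyl groups leave in the last step.

**21 to 18 and 4 (ring F).** The E4–O–F1 bond is cut on the side of F1, the carbon flanked by two CH groups, and the F4 hydroxyl is traced back to a formyl group (19, then formate 20). Cutting there lets the hindered oxygen act as the nucleophile and puts the electrophilic carbon para to a formyl group, which activates fluoride displacement in 4. The formyl group is afterwards exchanged for hydroxyl by peracid oxidation. The forward cycle has to achieve SNAr by a di-ortho-substituted phenoxide and an aryl-migrating Baeyer–Villiger step on an electron-rich aldehyde.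

**18 to 15 and 4 (ring E).** The same two-step cycle is used: the D6–O–E1 bond from 15 and 4 gives 16, and oxidation through 17 gives 18.

**15 to 10 and 12 (ring D).** Ring D needs its electrophilic carbon D1 next to the only CH and its future hydroxyl D6 ortho to D1. Bromo aldehyde 12 meets both conditions. The C4–O–D1 bond is formed under copper catalysis assisted by the ortho formyl group (13), and the formyl group is then oxidised through 14 to the D6 hydroxyl. Aldehyde 12 comes from 11 by formylation at either of its two equivalent free positions.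

**10 to 3 and two units of 4 (rings B and C).** Two further cycles are used: 10 from 8 (via 9), 8 from 7 and 4, 7 from 5 (via 6), and 5 from 3 and 4.

**3 to 1 (ring A).** The ring-A phenol comes from aldehyde 1 by the same oxidation through formate 2, which also serves as the simplest test of the unmasking step.

## Alternatives that were turned down

**Alternative 1:** The twelve hydroxyls on rings A to F that flank ether carbons are traced back to acetyl groups, giving dodecaacetyl heptamer A2. Its ethers can be assembled by SNAr, because each such ether carbon then lies between two activating acyl groups. The forward key step treats A2 with a strong, phosphate-buffered peracid and must convert all twelve aryl methyl ketones into aryl acetates by aryl migration, giving dodecaacetate A1.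

- In its favour: every ether bond is made by a doubly activated, metal-free SNAr reaction. The acetyl group serves as both activator and masked hydroxyl. The acetates of A1 come off by mild solvolysis, leaving only five methyl ethers for Lewis acid.
- Against it: twelve oxidations must all succeed on one molecule. The first migrations involve electron-poor, diacylated rings and need a forcing peracid. As acetoxy groups accumulate the rings become electron-rich, and the same oxidant can hydroxylate them or the trimethoxyphenyl ring G. A single methyl migration or unreacted ketone gives a mixture of near-identical compounds with no way back.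
- Comparison: Alternative 1 is as strong as or stronger than the chosen route in ether assembly and needs no organometallic chemistry. The chosen route uses the same carbonyl-activated SNAr logic but unmasks one hydroxyl per cycle from a formyl group under a mild peracid, so each oxidation is checked separately. Its single uncertain event sits on the terminal ring, where a conservative replacement exists.

**Alternative 2:** Ring D is cut at D2–D3, D1–D6 and D3–D4 into cyclobutenone A4, which carries the EFG trimer, and aryl ethynyl ether A5, which carries the ABC trimer. On heating, A4 should open to a vinylketene that adds across A5. The new cyclobutenone then opens, closes by a 6-electron electrocyclisation and tautomerises to A3 with the D3 hydroxyl free.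

- In its favour: it is highly convergent (trimer plus trimer) and metal-free. Its regiochemistry is set by ketene–ynol ether polarity. It builds the most awkward ring, with five oxygens and the vicinal D1/D6 diether, in one pericyclic cascade. Its longest linear sequence would be shorter than that of the chosen route.
- Against it: both partners are large and precious, yet the reaction is bimolecular and normally needs one partner in excess. A4 is a trioxygenated cyclobutenone of a type not reachable in a few dependable steps, and its vinylketene is heavily donor-substituted and prone to other reactions. A5 is an ethynyl ether of a di-ortho-substituted phenol, a class that polymerises and hydrates easily.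
- Comparison: Alternative 2 is stronger in convergence and in its handling of ring D. The chosen strategy keeps the annulation at the chain end, so only one large component is needed and the small partner 29 can be used in excess. Its precursor 21 comes from a uniform two-step cycle with the single building block 4.

**Alternative 3:** Ring C is cut at C2–C3 and C5–C6 into aryloxymalonyl dichloride A7 (C3–C4–C5, with DEFG on the C4 oxygen) and aryloxyglutaconate A8 (C2–C1–C6, with AB on the C1 oxygen and esters at C2 and C6). Heating should acylate both terminal carbons of A8 and aromatise to A6, a 3,5-diol with two ester groups.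

- In its favour: it is convergent (dimer plus tetramer), uses cheap classical acylation chemistry and no transition metal, and presets all ring-C oxygens.
- Against it: the vinylic C2 of A8 is the α-carbon of a vinylogous carbonate and only weakly nucleophilic, so O-acylation and pyranone formation are the expected competitors of the second C-acylation. A7 can lose acid to give an acylketene that dimerises. The acid set free threatens the enol ether link of A8 before the ring is aromatic. The two esters of A6 must afterwards be hydrolysed and decarboxylated, which adds steps on a large, sensitive molecule.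
- Comparison: Alternative 3 is stronger in convergence and reagent cost. The chosen route forms its new ring with exactly the final substituents, so no carbon has to be excised afterwards; the only surplus atoms, two ethyl groups, leave in the global deprotection.

Key step: step 15

Remark on the chemistry: the ring-G ethers are laid out as ethyl ethers and the alkoxyvinyl group as its Z isomer, because (Z)-2-ethoxyvinyllithium is the 2-alkoxyvinyl nucleophile that can be generated dependably. Compounds 1, 4, 11, 22, 23 and 29 are assumed to be purchasable.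

## Route

Step 1
Reactants: 1 2,4,6-trimethoxybenzaldehyde
Product: 3 2,4,6-trimethoxyphenol, via ring-A formate 2 (not isolated)
Conditions: mCPBA, CH2Cl2, 0 °C to rt; then K2CO3 (cat.), MeOH, rt
Reagents that add atoms: mCPBA (3-chloroperoxybenzoic acid), O=C(OO)c1cccc(Cl)c1
Why: Baeyer–Villiger (Dakin-type) oxidation; the aryl group, activated by two ortho and one para methoxy groups, should migrate in preference to hydrogen, and the aryl formate is cleaved by methanolysis.

Step 2
Reactants: 3 2,4,6-trimethoxyphenol; 4 4-fluoro-2,6-dimethoxybenzaldehyde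
Product: 5 dimer aldehyde AB (2,6-dimethoxy-4-(2,4,6-trimethoxyphenoxy)benzaldehyde)
Conditions: K2CO3, DMF, 110 °C, Ar
Reagents that add atoms: none
Why: SNAr; fluoride para to the formyl group is displaced by the hindered phenoxide at a carbon flanked only by CH, and the two methoxy groups of 4 are meta to the reacting carbon and do not deactivate it. Exclusion of air protects the electron-rich phenoxide.

Step 3
Reactants: 5 dimer aldehyde AB
Product: 7 dimer phenol AB (2,6-dimethoxy-4-(2,4,6-trimethoxyphenoxy)phenol), via dimer formate 6 (not isolated)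
Conditions: mCPBA, CH2Cl2, 0 °C to rt; then K2CO3 (cat.), MeOH, rt
Reagents that add atoms: mCPBA (3-chloroperoxybenzoic acid), O=C(OO)c1cccc(Cl)c1
Why: Baeyer–Villiger oxidation of an aldehyde whose migrating aryl carbon has two ortho methoxy groups and a para aryloxy group; aldehyde oxidation should be much faster than attack of the peracid on the alkoxyarene rings at 0 °C.

Step 4
Reactants: 7 dimer phenol AB; 4 4-fluoro-2,6-dimethoxybenzaldehyde
Product: 8 trimer aldehyde ABC (4-[3,5-dimethoxy-4-(2,4,6-trimethoxyphenoxy)phenoxy]-2,6-dimethoxybenzaldehyde)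
Conditions: K2CO3, DMF, 110 °C, Ar
Reagents that add atoms: none
Why: SNAr as in step 2; the B4 phenoxide has the same local environment as 3, so the same reactivity is expected.

Step 5
Reactants: 8 trimer aldehyde ABC
Product: 10 trimer phenol ABC (4-[3,5-dimethoxy-4-(2,4,6-trimethoxyphenoxy)phenoxy]-2,6-dimethoxyphenol), via trimer formate 9 (not isolated)
Conditions: mCPBA, CH2Cl2, 0 °C to rt; then K2CO3 (cat.), MeOH, rt
Reagents that add atoms: mCPBA (3-chloroperoxybenzoic acid), O=C(OO)c1cccc(Cl)c1
Why: Baeyer–Villiger oxidation with aryl migration and formate methanolysis, as in step 3.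

Step 6
Reactants: 11 5-bromo-1,2,3-trimethoxybenzene
Product: 12 6-bromo-2,3,4-trimethoxybenzaldehyde
Conditions: Cl2CHOMe, TiCl4, CH2Cl2, 0 °C; then H2O
Reagents that add atoms: dichloromethyl methyl ether, COC(Cl)Cl; water, O
Why: Rieche formylation; the two free positions of 11 are equivalent, each ortho to one methoxy group and para to another, so a single aldehyde with bromine ortho to the formyl group should result.

Step 7
Reactants: 10 trimer phenol ABC; 12 6-bromo-2,3,4-trimethoxybenzaldehyde
Product: 13 tetramer aldehyde ABCD (6-{4-[3,5-dimethoxy-4-(2,4,6-trimethoxyphenoxy)phenoxy]-2,6-dimethoxyphenoxy}-2,3,4-trimethoxybenzaldehyde)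
Conditions: CuI (10 mol%), picolinic acid (20 mol%), K3PO4, DMSO, 90 °C, Ar
Reagents that add atoms: none
Why: Ullmann-type copper-catalysed C–O coupling; the ortho formyl group activates the C–Br bond, the bromine-bearing carbon has a CH neighbour (D2), and the picolinic acid system is one that accepts di-ortho-substituted phenols.

Step 8
Reactants: 13 tetramer aldehyde ABCD
Product: 15 tetramer phenol ABCD (hydroxyl at D6), via tetramer formate 14 (not isolated)
Conditions: mCPBA, CH2Cl2, 0 °C to rt; then K2CO3 (cat.), MeOH, rt
Reagents that add atoms: mCPBA (3-chloroperoxybenzoic acid), O=C(OO)c1cccc(Cl)c1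
Why: Baeyer–Villiger oxidation; the migrating carbon D6 carries an ortho aryloxy and an ortho methoxy group on a tetra-oxygenated ring, so aryl migration should dominate. The oxidant is kept close to one equivalent because the product is a para-methoxyphenol.

Step 9
Reactants: 15 tetramer phenol ABCD; 4 4-fluoro-2,6-dimethoxybenzaldehyde
Product: 16 pentamer aldehyde ABCDE (formyl at E4)
Conditions: K2CO3, DMF, 110 °C, Ar
Reagents that add atoms: none
Why: SNAr; the D6 phenoxide is hindered, but it attacks an unhindered carbon para to a formyl group, which forms the D6–O–E1 ether.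

Step 10
Reactants: 16 pentamer aldehyde ABCDE
Product: 18 pentamer phenol ABCDE (hydroxyl at E4), via pentamer formate 17 (not isolated)
Conditions: mCPBA, CH2Cl2, 0 °C to rt; then K2CO3 (cat.), MeOH, rt
Reagents that add atoms: mCPBA (3-chloroperoxybenzoic acid), O=C(OO)c1cccc(Cl)c1
Why: Baeyer–Villiger oxidation with aryl migration and formate methanolysis, as in step 3.

Step 11
Reactants: 18 pentamer phenol ABCDE; 4 4-fluoro-2,6-dimethoxybenzaldehyde
Product: 19 hexamer aldehyde ABCDEF (formyl at F4)
Conditions: K2CO3, DMF, 110 °C, Ar
Reagents that add atoms: none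
Why: SNAr as in step 2; it forms the E4–O–F1 ether.

Step 12
Reactants: 19 hexamer aldehyde ABCDEF
Product: 21 hexamer phenol ABCDEF (hydroxyl at F4), via hexamer formate 20 (not isolated)
Conditions: mCPBA, CH2Cl2, 0 °C to rt; then K2CO3 (cat.), MeOH, rt
Reagents that add atoms: mCPBA (3-chloroperoxybenzoic acid), O=C(OO)c1cccc(Cl)c1
Why: Baeyer–Villiger oxidation with aryl migration and formate methanolysis, as in step 3.

Step 13
Reactants: 22 (Z)-1-bromo-2-ethoxyethene; 23 chromium hexacarbonyl Cr(CO)6
Product: 26 tetramethylammonium pentacarbonyl[(Z)-3-ethoxyacryloyl]chromate, via (Z)-2-ethoxyvinyllithium 24 (not isolated), via lithium acylchromate 25 (not isolated)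
Conditions: n-BuLi, Et2O, −78 °C; addition to 23 in THF, −78 to 0 °C; then Me4NBr, H2O, 0 °C
Reagents that add atoms: tetramethylammonium bromide, C[N+](C)(C)C.[Br-]
Why: Bromine–lithium exchange on the Z bromide gives the oxygen-chelated, configurationally stable vinyllithium, which adds to a carbonyl ligand of Cr(CO)6 (the acylmetalate stage of the Fischer carbene synthesis). Cation exchange gives a storable ammonium acylate.

Step 14
Reactants: 26 tetramethylammonium pentacarbonyl[(Z)-3-ethoxyacryloyl]chromate; 21 hexamer phenol ABCDEF
Product: 28 pentacarbonyl[(ABCDEF-aryloxy)((Z)-2-ethoxyvinyl)carbene]chromium, via acetoxycarbene complex 27 (not isolated)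
Conditions: AcBr, CH2Cl2, −40 °C; then 21, −40 to 0 °C, Ar
Reagents that add atoms: none
Why: O-acylation of the acylmetalate gives the acyloxycarbene, a mixed-anhydride equivalent whose carbene carbon undergoes addition–elimination with alcohols and phenols, acetate being the better leaving group. Complex 26 and AcBr are used in excess over 21, with AcBr kept below 26 so that no free acyl bromide meets the phenol.

Step 15
Reactants: 28 pentacarbonyl[(ABCDEF-aryloxy)((Z)-2-ethoxyvinyl)carbene]chromium; 29 ethoxyacetylene
Product: 31 heptamer phenol (ring G 3,5-diethoxy-4-hydroxyphenyl ether of 21), via dienylcarbene complex 30 (not isolated)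
Conditions: 29 (1.5 equiv, slow addition), THF, −20 to 25 °C, Ar; then CO (1 atm), hν (450 nm), 25 °C
Reagents that add atoms: none
Why: Proposed new method: the nucleophilic CH terminus of ynol ether 29 adds to the electrophilic aryloxycarbene carbon of 28 (directly, or after thermal loss of one carbonyl ligand), and the resulting chromacyclobutene opens to dienylcarbene 30, which forms the G1–G6 bond and places the new carbene centre on the ethoxy-bearing carbon G5. Visible light then moves one carbonyl ligand onto G5 to give a chromium-bound dienylketene (G4–G5 bond), whose ketene carbon G4 closes ring G onto the ethoxyvinyl terminus G3 by a thermal disrotatory 6-electron electrocyclisation (G3–G4 bond); tautomerisation of the cyclohexadienone gives the G4 phenol, and carbon monoxide returns the metal as Cr(CO)6. The closest known reaction types are the Dötz benzannulation of alkenyl(alkoxy)carbene chromium complexes with terminal alkynes, the insertion of ynamines and alkoxyalkynes into Fischer carbenes, and the photochemical benzannulation of dienyl(alkoxy)carbene chromium complexes to ortho-alkoxyphenols; their combination on an aryloxycarbene with an alkoxyacetylene has not been shown. No stereocentre is formed. The regiochemistry needed, ethoxy ortho and aryloxy para to the new hydroxyl, is secured by the polarisation of the terminal ynol ether, which can bond to the carbene carbon only through its CH carbon. Ring closure needs G5 and G2 cis about G1=G6 as drawn for 30; the push–pull character of this triply oxygenated diene and the irradiation should let the double-bond isomers interconvert, and the Z geometry at G2=G3 is lost on aromatisation. Slow addition of 29 keeps a second alkyne insertion behind the first, since 30 is an alkoxy-stabilised and therefore less electrophilic carbene than 28. The 4-electron closure of the vinylketene to a cyclobutenone is the competing pericyclic path and should lose to the 6-electron closure that leads to the arene.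

Step 16
Reactants: 31 heptamer phenol
Product: 32 target heptamer (CNP0304148.0)
Conditions: BBr3 (excess), CH2Cl2, −78 °C to rt; then MeOH, H2O, Ar
Reagents that add atoms: none
Why: Lewis-acid cleavage of aryl alkyl ethers; bromide attacks the methyl or ethyl carbon of each boron-activated ether, while the six diaryl ether oxygens offer no carbon open to SN2 attack and should survive. Quench and isolation are done without air and without base to protect the polyphenol.

## Compound list

1 | 2,4,6-trimethoxybenzaldehyde | COc1cc(OC)c(C=O)c(OC)c1 | starting material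
2 | 2,4,6-trimethoxyphenyl formate | COc1cc(OC)c(OC=O)c(OC)c1 | intermediate
3 | 2,4,6-trimethoxyphenol (ring A) | COc1cc(OC)c(O)c(OC)c1 | intermediate
4 | 4-fluoro-2,6-dimethoxybenzaldehyde | COc1cc(F)cc(OC)c1C=O | starting material
5 | dimer aldehyde AB, 2,6-dimethoxy-4-(2,4,6-trimethoxyphenoxy)benzaldehyde | COc1cc(OC)c(Oc2cc(OC)c(C=O)c(OC)c2)c(OC)c1 | intermediate
6 | dimer formate AB, 2,6-dimethoxy-4-(2,4,6-trimethoxyphenoxy)phenyl formate | COc1cc(OC)c(Oc2cc(OC)c(OC=O)c(OC)c2)c(OC)c1 | intermediate
7 | dimer phenol AB, 2,6-dimethoxy-4-(2,4,6-trimethoxyphenoxy)phenol | COc1cc(OC)c(Oc2cc(OC)c(O)c(OC)c2)c(OC)c1 | intermediate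
8 | trimer aldehyde ABC, 4-[3,5-dimethoxy-4-(2,4,6-trimethoxyphenoxy)phenoxy]-2,6-dimethoxybenzaldehyde | COc1cc(OC)c(Oc2cc(OC)c(Oc3cc(OC)c(C=O)c(OC)c3)c(OC)c2)c(OC)c1 | intermediate
9 | trimer formate ABC, formate ester of 10 | COc1cc(OC)c(Oc2cc(OC)c(Oc3cc(OC)c(OC=O)c(OC)c3)c(OC)c2)c(OC)c1 | intermediate
10 | trimer phenol ABC, 4-[3,5-dimethoxy-4-(2,4,6-trimethoxyphenoxy)phenoxy]-2,6-dimethoxyphenol | COc1cc(OC)c(Oc2cc(OC)c(Oc3cc(OC)c(O)c(OC)c3)c(OC)c2)c(OC)c1 | intermediate
11 | 5-bromo-1,2,3-trimethoxybenzene | COc1cc(Br)cc(OC)c1OC | starting material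
12 | 6-bromo-2,3,4-trimethoxybenzaldehyde | COc1cc(Br)c(C=O)c(OC)c1OC | intermediate
13 | tetramer aldehyde ABCD, 2,3,4-trimethoxybenzaldehyde carrying at C6 the aryloxy group of 10 (formyl at D6) | COc1cc(OC)c(Oc2cc(OC)c(Oc3cc(OC)c(Oc4cc(OC)c(OC)c(OC)c4C=O)c(OC)c3)c(OC)c2)c(OC)c1 | intermediate
14 | tetramer formate ABCD, formate ester of 15 | COc1cc(OC)c(Oc2cc(OC)c(Oc3cc(OC)c(Oc4cc(OC)c(OC)c(OC)c4OC=O)c(OC)c3)c(OC)c2)c(OC)c1 | intermediate
15 | tetramer phenol ABCD, 2,3,4-trimethoxyphenol carrying at C6 the aryloxy group of 10 (hydroxyl at D6) | COc1cc(OC)c(Oc2cc(OC)c(Oc3cc(OC)c(Oc4cc(OC)c(OC)c(OC)c4O)c(OC)c3)c(OC)c2)c(OC)c1 | intermediate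
16 | pentamer aldehyde ABCDE, 2,6-dimethoxybenzaldehyde carrying at C4 the aryloxy group of 15 (formyl at E4) | COc1cc(OC)c(Oc2cc(OC)c(Oc3cc(OC)c(Oc4cc(OC)c(OC)c(OC)c4Oc4cc(OC)c(C=O)c(OC)c4)c(OC)c3)c(OC)c2)c(OC)c1 | intermediate
17 | pentamer formate ABCDE, formate ester of 18 | COc1cc(OC)c(Oc2cc(OC)c(Oc3cc(OC)c(Oc4cc(OC)c(OC)c(OC)c4Oc4cc(OC)c(OC=O)c(OC)c4)c(OC)c3)c(OC)c2)c(OC)c1 | intermediate
18 | pentamer phenol ABCDE, 2,6-dimethoxyphenol carrying at C4 the aryloxy group of 15 (hydroxyl at E4) | COc1cc(OC)c(Oc2cc(OC)c(Oc3cc(OC)c(Oc4cc(OC)c(OC)c(OC)c4Oc4cc(OC)c(O)c(OC)c4)c(OC)c3)c(OC)c2)c(OC)c1 | intermediate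
19 | hexamer aldehyde ABCDEF, 2,6-dimethoxybenzaldehyde carrying at C4 the aryloxy group of 18 (formyl at F4) | COc1cc(OC)c(Oc2cc(OC)c(Oc3cc(OC)c(Oc4cc(OC)c(OC)c(OC)c4Oc4cc(OC)c(Oc5cc(OC)c(C=O)c(OC)c5)c(OC)c4)c(OC)c3)c(OC)c2)c(OC)c1 | intermediate
20 | hexamer formate ABCDEF, formate ester of 21 | COc1cc(OC)c(Oc2cc(OC)c(Oc3cc(OC)c(Oc4cc(OC)c(OC)c(OC)c4Oc4cc(OC)c(Oc5cc(OC)c(OC=O)c(OC)c5)c(OC)c4)c(OC)c3)c(OC)c2)c(OC)c1 | intermediate
21 | hexamer phenol ABCDEF, 2,6-dimethoxyphenol carrying at C4 the aryloxy group of 18 (hydroxyl at F4, fourteen methoxy groups) | COc1cc(OC)c(Oc2cc(OC)c(Oc3cc(OC)c(Oc4cc(OC)c(OC)c(OC)c4Oc4cc(OC)c(Oc5cc(OC)c(O)c(OC)c5)c(OC)c4)c(OC)c3)c(OC)c2)c(OC)c1 | intermediate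
22 | (Z)-1-bromo-2-ethoxyethene | CCO/C=C\Br | starting material
23 | chromium hexacarbonyl, Cr(CO)6 | O=C=[Cr](=C=O)(=C=O)(=C=O)(=C=O)=C=O | starting material
24 | (Z)-2-ethoxyvinyllithium | CCO/C=C\[Li] | intermediate
25 | lithium pentacarbonyl[(Z)-3-ethoxyacryloyl]chromate | CCO/C=C\C([O-])=[Cr](=C=O)(=C=O)(=C=O)(=C=O)=C=O.[Li+] | intermediate
26 | tetramethylammonium pentacarbonyl[(Z)-3-ethoxyacryloyl]chromate | CCO/C=C\C([O-])=[Cr](=C=O)(=C=O)(=C=O)(=C=O)=C=O.C[N+](C)(C)C | intermediate
27 | pentacarbonyl[acetoxy((Z)-2-ethoxyvinyl)carbene]chromium | CCO/C=C\C(OC(C)=O)=[Cr](=C=O)(=C=O)(=C=O)(=C=O)=C=O | intermediate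
28 | pentacarbonyl[(ABCDEF-aryloxy)((Z)-2-ethoxyvinyl)carbene]chromium, (CO)5Cr=C(OAr)CH=CHOEt with ArO the aryloxy group of 21 | COc1cc(OC)c(Oc2cc(OC)c(Oc3cc(OC)c(Oc4cc(OC)c(OC)c(OC)c4Oc4cc(OC)c(Oc5cc(OC)c(OC(/C=C\OCC)=[Cr](=C=O)(=C=O)(=C=O)(=C=O)=C=O)c(OC)c5)c(OC)c4)c(OC)c3)c(OC)c2)c(OC)c1 | intermediate
29 | ethoxyacetylene | C#COCC | starting material
30 | pentacarbonyl[(2E,4Z)-1,5-diethoxy-3-(ABCDEF-aryloxy)penta-2,4-dien-1-ylidene]chromium | COc1cc(OC)c(Oc2cc(OC)c(Oc3cc(OC)c(Oc4cc(OC)c(OC)c(OC)c4Oc4cc(OC)c(Oc5cc(OC)c(OC(=C/C(OCC)=[Cr](=C=O)(=C=O)(=C=O)(=C=O)=C=O)/C=C\OCC)c(OC)c5)c(OC)c4)c(OC)c3)c(OC)c2)c(OC)c1 | intermediate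
31 | heptamer phenol, 2,6-diethoxyphenol carrying at C4 the aryloxy group of 21 (ring G 3,5-diethoxy-4-hydroxyphenyl) | COc1cc(OC)c(Oc2cc(OC)c(Oc3cc(OC)c(Oc4cc(OC)c(OC)c(OC)c4Oc4cc(OC)c(Oc5cc(OC)c(Oc6cc(OCC)c(O)c(OCC)c6)c(OC)c5)c(OC)c4)c(OC)c3)c(OC)c2)c(OC)c1 | intermediate
32 | CNP0304148.0, heptamer with seventeen free hydroxyls | Oc1cc(O)c(Oc2cc(O)c(Oc3cc(O)c(Oc4cc(O)c(O)c(O)c4Oc4cc(O)c(Oc5cc(O)c(Oc6cc(O)c(O)c(O)c6)c(O)c5)c(O)c4)c(O)c3)c(O)c2)c(O)c1 | target

## Step count and least certain steps

Total step count: 16. Longest linear sequence: 14 steps (steps 1 to 5, 7 to 12, 14, 15 and 16, from 1 to 32). Steps 6 and 13 are one-step side branches.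

**Step 15 (key step).** The most likely failure is that the sequence halts after alkyne insertion. The new carbene centre is stabilised by its ethoxy group and by the donor diene, so uptake of a carbonyl ligand may not occur even under irradiation. Further alkyne units may then insert, or the metal may be lost without ring closure. The electrophilic aryloxycarbene may also lose its aryloxide to adventitious nucleophiles before the alkyne arrives.

The fallback uses the cycle already proven in the route and sets out from 21. SNAr with 4 (K2CO3, DMF, 110 °C) should give the heptamer aldehyde F1. Peracid oxidation gives the heptamer formate F2, and methanolysis gives the heptamer phenol with a 4-hydroxy-3,5-dimethoxyphenyl ring G F3. Treatment of F3 under the conditions of step 16 returns to the route at 32.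

**Step 14.** The hindered, weakly nucleophilic phenol may capture the thermally labile acyloxycarbene too slowly, so that decomposition of the acyloxycarbene, or exchange at the β-carbon of the ethoxyvinyl group, outruns bond formation at the carbene carbon.

The fallback sets out from 21 and bypasses the chromium chemistry. Chan–Lam coupling with 3,4,5-trimethoxyphenylboronic acid (Cu(OAc)2, pyridine, 4 Å molecular sieves, CH2Cl2, air) is a reaction type that accepts di-ortho-substituted phenols and should give the heptadeca-O-methyl heptamer F4. Treatment with BBr3 as in step 16 returns to the route at 32.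

**Step 16.** Cleavage of the sixteen ethers may stay incomplete as partly cleaved boron aryloxides precipitate, and the free polyphenol may degrade oxidatively during purification.

The fallback sets out from 31. After the BBr3 treatment the crude product is not isolated but acetylated (Ac2O, pyridine) to the heptadecaacetate F8. This is stable, can be purified on silica and separated from under-cleaved material, which can be resubmitted. Acidic methanolysis (HCl, MeOH, 40 °C, Ar) then returns to the route at 32.

**Step 7.** Copper-mediated C–O bond formation between a di-ortho-substituted phenoxide and an ortho-substituted bromide may be slow. Reductive loss of bromine and base-induced degradation of the aldehyde may then take over.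

The fallback sets out from 10 and replaces catalysis by SNAr. Formylation of 5-fluoro-1,2,3-trimethoxybenzene as in step 6 should give 6-fluoro-2,3,4-trimethoxybenzaldehyde F5. Its fluoride, ortho to the formyl group, is displaced by the phenoxide of 10 (Cs2CO3, DMSO, 120 °C), which returns to the route at 13.

**Step 12 (and the other peracid steps 3, 5, 8 and 10).** The peracid may over-oxidise the electron-rich product phenol or the polyalkoxyarene rings to quinones. This becomes more likely as the oligomer grows.

The fallback for the last cycle sets out from 18 and uses no oxidant. 4-Bromo-2,6-dimethoxyphenol is benzylated (benzyl bromide, K2CO3) to 2-(benzyloxy)-5-bromo-1,3-dimethoxybenzene F6. Copper-catalysed coupling of F6 with 18 (CuI, picolinic acid, K3PO4, DMSO, 100 °C) should give the hexamer benzyl ether F7. Hydrogenolysis (H2, Pd/C, EtOAc/MeOH) returns to the route at 21.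

## Further compounds

F1 | step 15 | heptamer aldehyde, 2,6-dimethoxybenzaldehyde carrying at C4 the aryloxy group of 21 | COc1cc(OC)c(Oc2cc(OC)c(Oc3cc(OC)c(Oc4cc(OC)c(OC)c(OC)c4Oc4cc(OC)c(Oc5cc(OC)c(Oc6cc(OC)c(C=O)c(OC)c6)c(OC)c5)c(OC)c4)c(OC)c3)c(OC)c2)c(OC)c1
F2 | step 15 | heptamer formate, formate ester of F3 | COc1cc(OC)c(Oc2cc(OC)c(Oc3cc(OC)c(Oc4cc(OC)c(OC)c(OC)c4Oc4cc(OC)c(Oc5cc(OC)c(Oc6cc(OC)c(OC=O)c(OC)c6)c(OC)c5)c(OC)c4)c(OC)c3)c(OC)c2)c(OC)c1
F3 | step 15 | heptamer phenol with a 4-hydroxy-3,5-dimethoxyphenyl ring G | COc1cc(OC)c(Oc2cc(OC)c(Oc3cc(OC)c(Oc4cc(OC)c(OC)c(OC)c4Oc4cc(OC)c(Oc5cc(OC)c(Oc6cc(OC)c(O)c(OC)c6)c(OC)c5)c(OC)c4)c(OC)c3)c(OC)c2)c(OC)c1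
F4 | step 14 | heptadeca-O-methyl heptamer, 3,4,5-trimethoxyphenyl ether of 21 | COc1cc(OC)c(Oc2cc(OC)c(Oc3cc(OC)c(Oc4cc(OC)c(OC)c(OC)c4Oc4cc(OC)c(Oc5cc(OC)c(Oc6cc(OC)c(OC)c(OC)c6)c(OC)c5)c(OC)c4)c(OC)c3)c(OC)c2)c(OC)c1
F5 | step 7 | 6-fluoro-2,3,4-trimethoxybenzaldehyde | COc1cc(F)c(C=O)c(OC)c1OC
F6 | step 12 | 2-(benzyloxy)-5-bromo-1,3-dimethoxybenzene | COc1cc(Br)cc(OC)c1OCc1ccccc1
F7 | step 12 | hexamer benzyl ether, O-benzyl ether of 21 at F4 | COc1cc(OC)c(Oc2cc(OC)c(Oc3cc(OC)c(Oc4cc(OC)c(OC)c(OC)c4Oc4cc(OC)c(Oc5cc(OC)c(OCc6ccccc6)c(OC)c5)c(OC)c4)c(OC)c3)c(OC)c2)c(OC)c1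
F8 | step 16 | heptadecaacetate of 32 | CC(=O)Oc1cc(OC(C)=O)c(Oc2cc(OC(C)=O)c(Oc3cc(OC(C)=O)c(Oc4cc(OC(C)=O)c(OC(C)=O)c(OC(C)=O)c4Oc4cc(OC(C)=O)c(Oc5cc(OC(C)=O)c(Oc6cc(OC(C)=O)c(OC(C)=O)c(OC(C)=O)c6)c(OC(C)=O)c5)c(OC(C)=O)c4)c(OC(C)=O)c3)c(OC(C)=O)c2)c(OC(C)=O)c1
A1 | alternative 1 | dodecaacetate penta-O-methyl ether of the target | COc1cc(OC(C)=O)c(Oc2cc(OC(C)=O)c(Oc3cc(OC(C)=O)c(Oc4cc(OC(C)=O)c(OC)c(OC(C)=O)c4Oc4cc(OC(C)=O)c(Oc5cc(OC(C)=O)c(Oc6cc(OC)c(OC)c(OC)c6)c(OC(C)=O)c5)c(OC(C)=O)c4)c(OC(C)=O)c3)c(OC(C)=O)c2)c(OC(C)=O)c1
A2 | alternative 1 | dodecaacetyl penta-O-methyl heptamer | COc1cc(C(C)=O)c(Oc2cc(C(C)=O)c(Oc3cc(C(C)=O)c(Oc4cc(C(C)=O)c(OC)c(C(C)=O)c4Oc4cc(C(C)=O)c(Oc5cc(C(C)=O)c(Oc6cc(OC)c(OC)c(OC)c6)c(C(C)=O)c5)c(C(C)=O)c4)c(C(C)=O)c3)c(C(C)=O)c2)c(C(C)=O)c1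
A3 | alternative 2 | hexadeca-O-methyl heptamer with free D3 hydroxyl | COc1cc(OC)c(Oc2cc(OC)c(Oc3cc(OC)c(Oc4cc(O)c(OC)c(OC)c4Oc4cc(OC)c(Oc5cc(OC)c(Oc6cc(OC)c(OC)c(OC)c6)c(OC)c5)c(OC)c4)c(OC)c3)c(OC)c2)c(OC)c1
A4 | alternative 2 | racemic 2-(EFG-aryloxy)-3,4-dimethoxycyclobut-2-en-1-one | COC1C(=O)C(Oc2cc(OC)c(Oc3cc(OC)c(Oc4cc(OC)c(OC)c(OC)c4)c(OC)c3)c(OC)c2)=C1OC
A5 | alternative 2 | ABC aryl ethynyl ether, ethynyl ether of 10 | COc1cc(OC)c(Oc2cc(OC)c(Oc3cc(OC)c(OC#C)c(OC)c3)c(OC)c2)c(OC)c1
A6 | alternative 3 | heptamer with ring C as dimethyl 3,5-dihydroxy-2,6-dicarboxylate | COc1cc(OC)c(Oc2cc(OC)c(Oc3c(C(=O)OC)c(O)c(Oc4cc(OC)c(OC)c(OC)c4Oc4cc(OC)c(Oc5cc(OC)c(Oc6cc(OC)c(OC)c(OC)c6)c(OC)c5)c(OC)c4)c(O)c3C(=O)OC)c(OC)c2)c(OC)c1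
A7 | alternative 3 | (DEFG-aryloxy)malonyl dichloride | O=C(Cl)C(Oc1cc(OC)c(OC)c(OC)c1Oc1cc(OC)c(Oc2cc(OC)c(Oc3cc(OC)c(OC)c(OC)c3)c(OC)c2)c(OC)c1)C(Cl)=O
A8 | alternative 3 | dimethyl (E)-3-(AB-aryloxy)glutaconate | COC(=O)/C=C(/Oc1c(OC)cc(Oc2c(OC)cc(OC)cc2OC)cc1OC)CC(=O)OC
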